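With Z in the flask, J sits bound far more than free: for the charge of noon, bound over free is 3490.

    L + Z → J + Q (k1 = 103 M⁻¹ s⁻¹)
    Z + J ⇌ Z.J, settled at all times (K2 = 1.47 × 10⁶ M⁻¹)
    Z + J ⇌ E, settled at all times (K3 = 1.17 × 10⁵ M⁻¹)
    Q → G (k4 = 0.0911 s⁻¹)
all flasks: L 2.0 mM; time 8.0 s
- noon: Z 1.10 equiv
- dawn: Z 1.70 equiv
- spring: Z 2.50 equiv
* part of the L that has reacted at the end, noon
* part of the L that has reacted at the end, dawn
* part of the L that has reacted at the end, spring
* what raising the equivalents of Z from its lowest to its highest value here does to the part of the L that has reacted (changes below 5 percentage points count as none) (no change / it falls / it rises)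

1. Divide the loss of Z by the loss of L and time drops out. The first step takes one Z per L, and the J it makes takes a second Z as far as J is bound. So the Z cost, 2.00 Z gone per L reacted, is a plain count. As long as this cost holds, the Z of noon pays for 55.0% of the L, which makes Z the limiting reagent there.

2. Let f be the part of L reacted, e the equivalents of Z, and τ the rate constant of the first step times the charged c(L) times the time, here 1.65. For a cost n, the rate law integrates to (e − n·f)/(e(1 − f)) = exp((e − n)τ).

3. Upper bound: n is one, as if J were never bound. You get 66.3% for noon, 84.0% for dawn and 94.8% for spring.

4. Lower bound: n is the Z cost. You get 48.6% for noon, 68.9% for dawn and 86.5% for spring.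

5. Tightening: with c(Z) down to a tenth of the noon charge, the cost is still 2.00. So I commit to the lower ends.

6. The forecast says 48.6%, 68.8% and 86.5%, and of the part reacted as Z goes up: it rises. Its ground is that “each L consumed removes about two Z”. Its figures stand level with the lower ends of the brackets .

7. The simulation gives 48.6%, 68.9% and 86.5%. Of the part reacted as Z goes up: it rises, by 38 percentage points.

The difference in equivalents of Z is the main reason for the rise: spring without its extra Z reaches 48.6%, not 86.5%. At the Z cost of 2.00, the 48.6% reacted leaves 11.6% of the charged Z free, and noon reads 11.7%. For a flask like spring with 1.2 mM of L, τ is 0.989, and the same cost gives 76.2%; that flask reads 76.2%.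

The rate constants are made up; the rest is arithmetic.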